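**Retrosynthetic overview**
1. Target 16 ⇐ 13: the lactone ring is closed last through the C12–O6 bond by a one-flask allylic C–H oxidative lactonisation (key step, proposed new method).
2. 13 ⇐ 12: both oxiranes come from one double hydroxyl-directed epoxidation (four C–O bonds, four stereocentres).
3. 12 ⇐ 11: the ten-membered carbocycle is formed first, by Nozaki–Hiyama allylation (C6–C7).
4. 11 ⇐ 9 + 10 (vinylogous aldol, C2–C3); 9 ⇐ lactone 4 by aminolysis/angeloylation (C8–O), reduction and ene-chlorination.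
5. 4 ⇐ prenal + senecioate dienolate (C8–C9). All skeletal carbons come from three C5 units plus angelic acid. Ring order: carbocycle → two oxiranes → lactone.

Assumption: the SMILES is taken as drawn, i.e. (1R,2S,4R,5R,6S,7R,8S,10S) with a trans-fused 6,12-lactone, a trans 4,5-epoxide, a cis 1,10-epoxide and an 8-angelate; germacrane numbering is used throughout.

Step 1
Reactants: 1 methyl 3-methylbut-2-enoate
Product: 2 [(1-methoxy-3-methylbuta-1,3-dien-1-yl)oxy]trimethylsilane
Conditions: LiN(i-Pr)2, THF, −78 °C; TMSCl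
Reagents that add atoms: chlorotrimethylsilane C[Si](C)(C)Cl
Why: Kinetic γ-deprotonation of the senecioate and O-silylation (silyl ketene acetal formation) give the cross-conjugated silyl dienolate, with no stereocentre formed.

Step 2
Reactants: 2 [(1-methoxy-3-methylbuta-1,3-dien-1-yl)oxy]trimethylsilane; 3 3-methylbut-2-enal (prenal)
Product: 4 (6S)-4-methyl-6-(2-methylprop-1-en-1-yl)-5,6-dihydro-2H-pyran-2-one
Conditions: Cu(OTf)2 (10 mol%), (S)-Tol-BINAP (11 mol%), Bu4N[Ph3SiF2] (20 mol%), THF, −78 to 23 °C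
Reagents that add atoms: none
Why: Catalytic asymmetric vinylogous Mukaiyama aldol through a chiral copper dienolate adds the γ-carbon 1,2 to prenal, the ligand setting C8 as S (the ligand antipode is matched to the 6S lactone in a test run), and the cis aldolate lactonises in situ, which locks the future 1(10) alkene as Z.

Step 3
Reactants: 4 (6S)-4-methyl-6-(2-methylprop-1-en-1-yl)-5,6-dihydro-2H-pyran-2-one; 5 angelic acid [(2Z)-2-methylbut-2-enoic acid]
Product: 7 (2Z,5S)-N-methoxy-N,3,7-trimethyl-5-{[(2Z)-2-methylbut-2-enoyl]oxy}octa-2,6-dienamide, via ring-opened hydroxy Weinreb amide 6 (not isolated)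
Conditions: MeNH(OMe)·HCl, i-PrMgCl, THF, −20 °C; then premixed 5/2,4,6-trichlorobenzoyl chloride/Et3N, DMAP, −20 to 23 °C
Reagents that add atoms: N,O-dimethylhydroxylamine hydrochloride CNOC.Cl
Why: Weinreb aminolysis opens the lactone with the Z alkene intact and the liberated C8 magnesium alkoxide is esterified in the same flask by Yamaguchi acylation (C–O bond), conditions that do not touch C8 and do not isomerise angelate to tiglate.

Step 4
Reactants: 7 (2Z,5S)-N-methoxy-N,3,7-trimethyl-5-{[(2Z)-2-methylbut-2-enoyl]oxy}octa-2,6-dienamide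
Product: 8 (4S,6Z)-2,6-dimethyl-8-oxoocta-2,6-dien-4-yl (2Z)-2-methylbut-2-enoate
Conditions: Cp2Zr(H)Cl (1.5 equiv), THF, 23 °C, 20 min
Reagents that add atoms: none
Why: Schwartz reduction of a tertiary amide stops at the aldehyde and leaves the angelate ester and the trisubstituted alkenes alone, giving the Z-enal.

Step 5
Reactants: 8 (4S,6Z)-2,6-dimethyl-8-oxoocta-2,6-dien-4-yl (2Z)-2-methylbut-2-enoate
Product: 9 (4S,6Z)-3-chloro-2,6-dimethyl-8-oxoocta-1,6-dien-4-yl (2Z)-2-methylbut-2-enoate (both C3 epimers)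
Conditions: N-chlorosuccinimide (1.1 equiv), PhSeCl (10 mol%), CH2Cl2, 23 °C
Reagents that add atoms: N-chlorosuccinimide O=C1CCC(=O)N1Cl
Why: Selenium-catalysed ene-type allylic chlorination attacks the only electron-rich alkene, placing chlorine on C7 and moving the double bond to C11=C13, and the C7 epimers are inconsequential because both give the same allylchromium in step 8.

Step 6
Reactants: 3 3-methylbut-2-enal (prenal)
Product: 10 tert-butyl(dimethyl){[(1E)-3-methylbuta-1,3-dien-1-yl]oxy}silane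
Conditions: TBSOTf, Et3N, Et2O, 0 °C
Reagents that add atoms: tert-butyldimethylsilyl trifluoromethanesulfonate CC(C)(C)[Si](C)(C)OS(=O)(=O)C(F)(F)F
Why: Soft enolisation (O-silylation then γ-deprotonation) gives the E silyl dienol ether of prenal.

Step 7
Reactants: 9 (4S,6Z)-3-chloro-2,6-dimethyl-8-oxoocta-1,6-dien-4-yl (2Z)-2-methylbut-2-enoate; 10 tert-butyl(dimethyl){[(1E)-3-methylbuta-1,3-dien-1-yl]oxy}silane
Product: 11 (4S,6Z,8S,10E)-3-chloro-8-hydroxy-2,6,10-trimethyl-12-oxododeca-1,6,10-trien-4-yl (2Z)-2-methylbut-2-enoate (C3 epimers)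
Conditions: (4R)-4-(1H-indol-3-ylmethyl)-3-(4-methylphenylsulfonyl)-2-phenyl-1,3,2-oxazaborolidin-5-one (30 mol%), i-PrOH (1.2 equiv), EtCN, −78 °C
Reagents that add atoms: none
Why: Enantioselective vinylogous Mukaiyama aldol in which the chiral boron Lewis acid activates the Z-enal for 1,2-attack by the γ-carbon of the dienol ether, giving the E-enal and setting C2 as S under catalyst control (the D-tryptophan-derived antipode, chosen by analogy with benzaldehyde aldols), while i-PrOH takes up the silyl group for turnover.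

Step 8
Reactants: 11 (4S,6Z,8S,10E)-3-chloro-8-hydroxy-2,6,10-trimethyl-12-oxododeca-1,6,10-trien-4-yl (2Z)-2-methylbut-2-enoate
Product: 12 (1(10)Z,2S,4E,6R,7S,8S)-2,6-dihydroxygermacra-1(10),4,11(13)-trien-8-yl (2Z)-2-methylbut-2-enoate
Conditions: CrCl2 (8 equiv), NaI (0.2 equiv), THF–DMF 4:1, 2 mM, slow addition, 23 °C
Reagents that add atoms: none
Why: Intramolecular Nozaki–Hiyama allylation in which the allylchromium adds through C7 to the C6 aldehyde via a chair transition state (6,7-anti, hence trans H6/H7) and on the allyl face anti to the C8 acyloxy group with H8 eclipsed (allylic 1,3-strain, Kishi-type model), giving C6 and C7 in the spatial arrangement of the target (6R,7S by CIP in 12).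

Step 9
Reactants: 12 (1(10)Z,2S,4E,6R,7S,8S)-2,6-dihydroxygermacra-1(10),4,11(13)-trien-8-yl (2Z)-2-methylbut-2-enoate
Product: 13 (1R,2S,4R,5R,6S,7S,8S,10S)-1,10:4,5-diepoxy-2,6-dihydroxygermacr-11(13)-en-8-yl (2Z)-2-methylbut-2-enoate
Conditions: VO(acac)2 (10 mol%), t-BuOOH (2.3 equiv, decane), CH2Cl2, 0 °C
Reagents that add atoms: tert-butyl hydroperoxide CC(C)(C)OO
Why: Vanadium-catalysed hydroxyl-directed epoxidation in which each allylic hydroxyl (C2–OH for the Z-1(10) alkene, C6–OH for the E-4,5 alkene) keeps its carbinol C–H in the alkene plane to avoid allylic 1,3-strain (with C9 and with C15) and delivers oxygen to the outer face syn to itself, giving both threo epoxy alcohols (1R,10S and 4R,5R), while the merely homoallylic 1,1-disubstituted isopropenyl group and the angelate react far more slowly.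

Step 10
Reactants: 13 (1R,2S,4R,5R,6S,7S,8S,10S)-1,10:4,5-diepoxy-2,6-dihydroxygermacr-11(13)-en-8-yl (2Z)-2-methylbut-2-enoate
Product: 16 (1R,2S,4R,5R,6S,7R,8S,10S)-8-[(2Z)-2-methylbut-2-enoyloxy]-1,10:4,5-diepoxy-2-hydroxygermacr-11(13)-en-12,6-olide (CNP0388761.1), via 12-hydroxy triol 14 (not isolated), via 6,12-lactol 15 (not isolated)
Conditions: SeO2 (0.3 equiv), t-BuOOH (3 equiv), CH2Cl2, 23 °C; then 4-acetamido-TEMPO (0.2 equiv), PhI(OAc)2 (2.3 equiv), same flask
Reagents that add atoms: tert-butyl hydroperoxide CC(C)(C)OO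
Why: Proposed new method: a one-flask selenium/oxoammonium relay allylic C–H lactonisation in which tetravalent selenium undergoes an ene reaction at C11=C13 and a [2,3]-shift that hydroxylates the C12 methyl (favoured over the hindered, electron-poor C7–H), the oxoammonium from 4-acetamido-TEMPO then oxidises only this primary allylic alcohol to the enal, the C6 hydroxyl closes the five-membered lactol (the ring-forming C12–O6 bond) and a second oxoammonium turnover gives the α-methylene lactone without changing any stereocentre, the closest known reactions being SeO2/t-BuOOH allylic hydroxylation and TEMPO/PhI(OAc)2 oxidative lactonisation of 1,4-diols, which have not been merged into one operation on an isopropenyl carbinol.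

**Compound list**
1 | methyl 3-methylbut-2-enoate | COC(=O)C=C(C)C | starting material
2 | [(1-methoxy-3-methylbuta-1,3-dien-1-yl)oxy]trimethylsilane (ketene acetal geometry not defined) | COC(O[Si](C)(C)C)=CC(C)=C | intermediate
3 | 3-methylbut-2-enal (prenal) | CC(C)=CC=O | starting material
4 | (6S)-4-methyl-6-(2-methylprop-1-en-1-yl)-5,6-dihydro-2H-pyran-2-one | CC(C)=C[C@@H]1CC(C)=CC(=O)O1 | intermediate
5 | angelic acid, (2Z)-2-methylbut-2-enoic acid | C/C=C(/C)C(=O)O | starting material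
6 | (2Z,5S)-5-hydroxy-N-methoxy-N,3,7-trimethylocta-2,6-dienamide (present as its chloromagnesium alkoxide) | CC(C)=C[C@@H](O)C/C(C)=C\C(=O)N(C)OC | intermediate
7 | (2Z,5S)-N-methoxy-N,3,7-trimethyl-5-{[(2Z)-2-methylbut-2-enoyl]oxy}octa-2,6-dienamide | CC(C)=C[C@@H](OC(=O)/C(C)=C\C)C/C(C)=C\C(=O)N(C)OC | intermediate
8 | (4S,6Z)-2,6-dimethyl-8-oxoocta-2,6-dien-4-yl (2Z)-2-methylbut-2-enoate | CC(C)=C[C@@H](OC(=O)/C(C)=C\C)C/C(C)=C\C=O | intermediate
9 | (4S,6Z)-3-chloro-2,6-dimethyl-8-oxoocta-1,6-dien-4-yl (2Z)-2-methylbut-2-enoate (both C3 epimers) | C=C(C)C(Cl)[C@@H](OC(=O)/C(C)=C\C)C/C(C)=C\C=O | intermediate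
10 | tert-butyl(dimethyl){[(1E)-3-methylbuta-1,3-dien-1-yl]oxy}silane | C=C(C)/C=C/O[Si](C)(C)C(C)(C)C | intermediate
11 | (4S,6Z,8S,10E)-3-chloro-8-hydroxy-2,6,10-trimethyl-12-oxododeca-1,6,10-trien-4-yl (2Z)-2-methylbut-2-enoate (C3 epimers) | O=C/C=C(\C)C[C@H](O)/C=C(/C)C[C@H](OC(=O)/C(C)=C\C)C(Cl)C(C)=C | intermediate
12 | (1(10)Z,2S,4E,6R,7S,8S)-2,6-dihydroxygermacra-1(10),4,11(13)-trien-8-yl (2Z)-2-methylbut-2-enoate | CC(=C)[C@H]1[C@H](O)/C=C(C)/C[C@H](O)/C=C(C)\C[C@@H]1OC(=O)/C(C)=C\C | intermediate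
13 | (1R,2S,4R,5R,6S,7S,8S,10S)-1,10:4,5-diepoxy-2,6-dihydroxygermacr-11(13)-en-8-yl (2Z)-2-methylbut-2-enoate | CC(=C)[C@H]1[C@H](O)[C@H]2O[C@]2(C)C[C@H](O)[C@H]2O[C@@]2(C)C[C@@H]1OC(=O)/C(C)=C\C | intermediate
14 | (1R,2S,4R,5R,6S,7S,8S,10S)-1,10:4,5-diepoxy-2,6,12-trihydroxygermacr-11(13)-en-8-yl (2Z)-2-methylbut-2-enoate | OCC(=C)[C@H]1[C@H](O)[C@H]2O[C@]2(C)C[C@H](O)[C@H]2O[C@@]2(C)C[C@@H]1OC(=O)/C(C)=C\C | intermediate
15 | (1R,2S,4R,5R,6S,7R,8S,10S)-1,10:4,5-diepoxy-2,12-dihydroxy-6,12-epoxygermacr-11(13)-en-8-yl (2Z)-2-methylbut-2-enoate (lactol, C12 epimers) | C=C1C(O)O[C@H]2[C@H]1[C@@H](OC(=O)/C(C)=C\C)C[C@]1(C)O[C@@H]1[C@@H](O)C[C@@]1(C)O[C@H]21 | intermediate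
16 | (1R,2S,4R,5R,6S,7R,8S,10S)-8-[(2Z)-2-methylbut-2-enoyloxy]-1,10:4,5-diepoxy-2-hydroxygermacr-11(13)-en-12,6-olide (CNP0388761.1) | C=C1C(=O)O[C@H]2[C@H]1[C@@H](OC(=O)/C(C)=C\C)C[C@]1(C)O[C@@H]1[C@@H](O)C[C@@]1(C)O[C@H]21 | target

**Step count**
Total steps: 10. Longest linear sequence: 9 (steps 1, 2, 3, 4, 5, 7, 8, 9, 10); step 6 is a one-step side branch.

**Three steps most likely to fail**

Step 10 (proposed new lactonisation). The selenium stage may stop short, or the oxoammonium stage may touch the C2 hydroxyl. The fallback uses known chemistry and runs the two stages apart. It sets out from 13: SeO2/t-BuOOH with a little salicylic acid gives the isolated triol 14, and MnO2 in CH2Cl2 then oxidises the allylic primary alcohol and the resulting lactol 15 to 16, the sequence used for costunolide-type lactones. If the oxidation stalls at 15, Pinnick oxidation (NaClO2, NaH2PO4, 2-methylbut-2-ene) gives (1R,2S,4R,5R,6S,7S,8S,10S)-8-angeloyloxy-1,10:4,5-diepoxy-2,6-dihydroxygermacr-11(13)-en-12-oic acid F1, which closes on mild acid work-up. The fallback comes back to the route at 16.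

Step 8 (macrocyclisation). Risks are oligomerisation, loss of angelate from the allylchromium by β-elimination, ionisation of the free Z-allylic alcohol, and the wrong face at C7. The fallback changes both the substrate and the allylmetal. It sets out from 11: TESOTf/2,6-lutidine gives the silyl ether (4S,6Z,8S,10E)-3-chloro-2,6,10-trimethyl-12-oxo-8-(triethylsilyloxy)dodeca-1,6,10-trien-4-yl (2Z)-2-methylbut-2-enoate F2. Umpolung allylation with Pd(PPh3)4 (10 mol%) and Et2Zn in THF at high dilution (π-allylpalladium to allylzinc, chair transition state, the mode proven for germacrene-type ten-membered rings) gives (1(10)Z,2S,4E,6R,7S,8S)-6-hydroxy-2-(triethylsilyloxy)germacra-1(10),4,11(13)-trien-8-yl (2Z)-2-methylbut-2-enoate F3. HF·pyridine then returns the route to 12. A chiral sulfonamide ligand on chromium is held in reserve if the C6/C7 face needs reagent control.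

Step 9 (double directed epoxidation). In the ring the facial outcome rests on conformational arguments, and the isopropenyl group could be over-epoxidised. The fallback moves the C2-directed epoxidation to the open chain, where allylic 1,3-strain control of Z-allylic alcohols is textbook. It sets out from 11: VO(acac)2/t-BuOOH (1.1 equiv) gives (4S,6S,7R,8S,10E)-3-chloro-6,7-epoxy-8-hydroxy-2,6,10-trimethyl-12-oxododeca-1,10-dien-4-yl (2Z)-2-methylbut-2-enoate F4. CrCl2 cyclisation as in step 8, with the cis-epoxide as turn element, gives (1R,2S,4E,6R,7S,8S,10S)-1,10-epoxy-2,6-dihydroxygermacra-4,11(13)-dien-8-yl (2Z)-2-methylbut-2-enoate F5. A single C6-directed VO(acac)2/t-BuOOH epoxidation of the 4,5-alkene then comes back to the route at 13.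

**Further compounds**
F1 | step 10 | (1R,2S,4R,5R,6S,7S,8S,10S)-8-angeloyloxy-1,10:4,5-diepoxy-2,6-dihydroxygermacr-11(13)-en-12-oic acid | OC(=O)C(=C)[C@H]1[C@H](O)[C@H]2O[C@]2(C)C[C@H](O)[C@H]2O[C@@]2(C)C[C@@H]1OC(=O)/C(C)=C\C
F2 | step 8 | (4S,6Z,8S,10E)-3-chloro-2,6,10-trimethyl-12-oxo-8-(triethylsilyloxy)dodeca-1,6,10-trien-4-yl (2Z)-2-methylbut-2-enoate | O=C/C=C(\C)C[C@H](O[Si](CC)(CC)CC)/C=C(/C)C[C@H](OC(=O)/C(C)=C\C)C(Cl)C(C)=C
F3 | step 8 | (1(10)Z,2S,4E,6R,7S,8S)-6-hydroxy-2-(triethylsilyloxy)germacra-1(10),4,11(13)-trien-8-yl (2Z)-2-methylbut-2-enoate | CC(=C)[C@H]1[C@H](O)/C=C(C)/C[C@H](O[Si](CC)(CC)CC)/C=C(C)\C[C@@H]1OC(=O)/C(C)=C\C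
F4 | step 9 | (4S,6S,7R,8S,10E)-3-chloro-6,7-epoxy-8-hydroxy-2,6,10-trimethyl-12-oxododeca-1,10-dien-4-yl (2Z)-2-methylbut-2-enoate | O=C/C=C(\C)C[C@H](O)[C@H]1O[C@@]1(C)C[C@H](OC(=O)/C(C)=C\C)C(Cl)C(C)=C
F5 | step 9 | (1R,2S,4E,6R,7S,8S,10S)-1,10-epoxy-2,6-dihydroxygermacra-4,11(13)-dien-8-yl (2Z)-2-methylbut-2-enoate | CC(=C)[C@H]1[C@H](O)/C=C(C)/C[C@H](O)[C@H]2O[C@@]2(C)C[C@@H]1OC(=O)/C(C)=C\C
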